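The synthesis rests on disconnecting the 2,4-dihydroxy-5,6-dimethylbenzoate ring (C1'–C6') that is esterified to the oxygen of the C3 methylene of the isochromanone; this ring is a C-methylated tetraketide. In one operation an acylketene, released by heating a diketo-dioxinone, acylates the primary alcohol (ester C–O bond), and the resulting triketo ester closes by aldol condensation (C1'–C6' bond) to the aromatic ring with both phenols free. The precursor is the (3R,4S)-isochromanone lactol carried as its 3-O-benzyl ether with a free hydroxymethyl group at C3. Its C4 centre comes from an oxazolidinone-directed methylation, and hydrogenolysis of the benzyl ketal finishes the synthesis.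

Key step: step 15

Remark: the (3R) hemiketal, with the C3 oxygen substituent axial and trans to the pseudoaxial C4 methyl group, is assumed to be the thermodynamically preferred anomer, so lactols and lactol ethers formed under equilibrating conditions are drawn in that form; metallated and catalyst-bound species are treated as reactive forms of the numbered compounds.

Step 1
Reactants: 1 4,5-dimethylresorcinol
Product: 3 2,4-dihydroxy-5,6-dimethylbenzaldehyde, via aryl iminium chloride 2 (not isolated)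
Conditions: POCl3, DMF, 0 °C to rt; then H2O, 50 °C
Reagents that add atoms: N,N-dimethylformamide, CN(C)C=O; water, O
Why: Vilsmeier–Haack formylation attacks the ring position para to one hydroxyl and ortho to the other (next to the C5 methyl group), the site that orcinol also uses, and the iminium salt is hydrolysed on work-up.

Step 2
Reactants: 3 2,4-dihydroxy-5,6-dimethylbenzaldehyde
Product: 4 2-hydroxy-4-methoxy-5,6-dimethylbenzaldehyde
Conditions: MeI (1.05 equiv), K2CO3 (1.05 equiv), acetone, rt
Reagents that add atoms: iodomethane, CI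
Why: Williamson ether synthesis with one equivalent of MeI alkylates the C4 phenol, because the C2 phenol is held in a hydrogen bond to the formyl group and is much less nucleophilic.

Step 3
Reactants: 4 2-hydroxy-4-methoxy-5,6-dimethylbenzaldehyde
Product: 5 2-hydroxy-4-methoxy-5,6-dimethylbenzoic acid
Conditions: NaClO2, NaH2PO4, 2-methyl-2-butene, t-BuOH/H2O, rt
Reagents that add atoms: sodium chlorite, [Na+].[O-]Cl=O
Why: Pinnick oxidation converts the aldehyde to the acid under buffered conditions, and the alkene scavenger removes the hypochlorous acid that could chlorinate the electron-rich ring.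

Step 4
Reactants: 5 2-hydroxy-4-methoxy-5,6-dimethylbenzoic acid
Product: 6 benzyl 2-(benzyloxy)-4-methoxy-5,6-dimethylbenzoate
Conditions: BnBr (2.4 equiv), K2CO3 (3 equiv), DMF, rt then 60 °C
Reagents that add atoms: benzyl bromide, BrCc1ccccc1
Why: Carboxylate alkylation followed by Williamson etherification of the chelated phenol on warming masks acid and phenol as benzyl groups that can later be removed together under neutral conditions.

Step 5
Reactants: 6 benzyl 2-(benzyloxy)-4-methoxy-5,6-dimethylbenzoate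
Product: 7 2-[3-(benzyloxy)-2-(benzyloxycarbonyl)-5-methoxy-6-methylphenyl]acetic acid
Conditions: LiN(i-Pr)2 (1.2 equiv), THF, −78 °C; CO2; aq. HCl
Reagents that add atoms: carbon dioxide, O=C=O
Why: Lateral lithiation of an ortho-toluate removes a proton only from the C6 methyl group, which is conjugated with the ester carbonyl (the C5 methyl group is not), and the benzylic anion is carboxylated by CO2.

Step 6
Reactants: 7 2-[3-(benzyloxy)-2-(benzyloxycarbonyl)-5-methoxy-6-methylphenyl]acetic acid; 8 (S)-4-benzyl-2-oxazolidinone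
Product: 10 (S)-4-benzyl-3-{2-[3-(benzyloxy)-2-(benzyloxycarbonyl)-5-methoxy-6-methylphenyl]acetyl}oxazolidin-2-one, via mixed pivalic anhydride 9 (not isolated)
Conditions: PivCl, Et3N, THF, −20 °C; then 8, LiCl, rt
Reagents that add atoms: none
Why: N-Acylation of the oxazolidinone through the mixed pivalic anhydride with LiCl/Et3N activation loads the Evans auxiliary without a strong base.

Step 7
Reactants: 10 (S)-4-benzyl-3-{2-[3-(benzyloxy)-2-(benzyloxycarbonyl)-5-methoxy-6-methylphenyl]acetyl}oxazolidin-2-one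
Product: 11 (S)-4-benzyl-3-{(2S)-2-[3-(benzyloxy)-2-(benzyloxycarbonyl)-5-methoxy-6-methylphenyl]propanoyl}oxazolidin-2-one
Conditions: NaN(SiMe3)2 (1.1 equiv), THF, −78 °C; MeI (5 equiv), −78 to −40 °C
Reagents that add atoms: iodomethane, CI
Why: In this Evans asymmetric alkylation the chelated Z-enolate is methylated on the face away from the benzyl group of the (S)-auxiliary, which sets the (S) benzylic centre that becomes C4 of the isochromanone.

Step 8
Reactants: 11 (S)-4-benzyl-3-{(2S)-2-[3-(benzyloxy)-2-(benzyloxycarbonyl)-5-methoxy-6-methylphenyl]propanoyl}oxazolidin-2-one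
Product: 12 (2S)-2-[3-(benzyloxy)-2-(benzyloxycarbonyl)-5-methoxy-6-methylphenyl]propanoic acid
Conditions: LiOH, H2O2, THF/H2O, 0 °C; Na2SO3; aq. HCl
Reagents that add atoms: hydrogen peroxide, OO
Why: Lithium hydroperoxide cleavage of the Evans imide attacks the exocyclic carbonyl at 0 °C without enolising the α-aryl centre, and the doubly ortho-substituted benzyl benzoate is too hindered to react.

Step 9
Reactants: 12 (2S)-2-[3-(benzyloxy)-2-(benzyloxycarbonyl)-5-methoxy-6-methylphenyl]propanoic acid
Product: 14 benzyl 2-(benzyloxy)-6-[(2S)-4-diazo-3-oxobutan-2-yl]-4-methoxy-5-methylbenzoate, via acid chloride 13 (not isolated)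
Conditions: (COCl)2, cat. DMF, CH2Cl2, 0 °C; then CH2N2 (3 equiv), Et2O, 0 °C
Reagents that add atoms: diazomethane, C=[N+]=[N-]
Why: Acylation of diazomethane by the acid chloride (first half of an Arndt–Eistert sequence) needs no amine base, so ketene formation and loss of the α-configuration should be avoided, and excess diazomethane takes up the HCl.

Step 10
Reactants: 14 benzyl 2-(benzyloxy)-6-[(2S)-4-diazo-3-oxobutan-2-yl]-4-methoxy-5-methylbenzoate
Product: 15 benzyl 2-(benzyloxy)-6-[(2S)-4-(benzyloxy)-3-oxobutan-2-yl]-4-methoxy-5-methylbenzoate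
Conditions: BnOH (3 equiv), Rh2(OAc)4 (1 mol %), CH2Cl2, rt
Reagents that add atoms: benzyl alcohol, OCc1ccccc1
Why: Rhodium-carbenoid O–H insertion into benzyl alcohol gives the protected hydroxymethyl ketone under neutral conditions that leave the enolisable benzylic centre alone, and both ortho positions of the arene are substituted, which blocks aromatic C–H insertion.

Step 11
Reactants: 15 benzyl 2-(benzyloxy)-6-[(2S)-4-(benzyloxy)-3-oxobutan-2-yl]-4-methoxy-5-methylbenzoate
Product: 17 (3R,4S)-3,8-dihydroxy-3-(hydroxymethyl)-6-methoxy-4,5-dimethylisochroman-1-one, via keto acid 16 (not isolated)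
Conditions: H2 (1 atm), Pd(OH)2/C, EtOAc, rt
Reagents that add atoms: none
Why: Catalytic hydrogenolysis cleaves the three O-benzyl groups under neutral conditions, and the freed salicylic acid adds to the ketone to close the six-membered lactol (ring–chain tautomerism), which hides the ketone so that C4 keeps its configuration while C3 settles as the (3R) hemiketal.

Step 12
Reactants: 17 (3R,4S)-3,8-dihydroxy-3-(hydroxymethyl)-6-methoxy-4,5-dimethylisochroman-1-one
Product: 18 (3R,4S)-3-(benzyloxy)-8-hydroxy-3-(hydroxymethyl)-6-methoxy-4,5-dimethylisochroman-1-one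
Conditions: BnOH (10 equiv), PPTS (0.1 equiv), 4 Å MS, CH2Cl2, rt
Reagents that add atoms: benzyl alcohol, OCc1ccccc1
Why: Acid-catalysed ketal exchange at the lactol carbon (Fischer-type glycosidation) is reversible, so the benzyloxy group should end up axial and trans to the pseudoaxial C4 methyl group, which is the (3R) ether, while this weak acid at room temperature should neither eliminate across C3–C4 nor enolise the masked ketone.

Step 13
Reactants: 19 2,2,6-trimethyl-4H-1,3-dioxin-4-one
Product: 20 2,2-dimethyl-6-(2-oxobutyl)-4H-1,3-dioxin-4-one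
Conditions: LiN(SiMe3)2 (2 equiv), 19 (2 equiv), THF, −78 °C; EtCOCl (1 equiv); aq. HCl
Reagents that add atoms: propanoyl chloride, CCC(Cl)=O
Why: γ-Acylation of the lithium dienolate of the dioxinone (vinylogous Claisen condensation) gives the keto-dioxinone, and a second equivalent of dienolate is supplied because the product is more acidic than the starting dioxinone.

Step 14
Reactants: 20 2,2-dimethyl-6-(2-oxobutyl)-4H-1,3-dioxin-4-one
Product: 21 2,2-dimethyl-6-(3-methyl-2,4-dioxopentyl)-4H-1,3-dioxin-4-one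
Conditions: LiN(i-Pr)2 (2.2 equiv), THF, −78 °C; MeC(O)N(OMe)Me, −78 to −20 °C; aq. HCl
Reagents that add atoms: N-methoxy-N-methylacetamide, CC(=O)N(C)OC
Why: Claisen-type acylation of the keto-dioxinone dianion occurs at its more basic terminal carbanion (the CH2 of the ethyl ketone), and the chelated tetrahedral intermediate of the Weinreb amide prevents over-addition.

Step 15
Reactants: 18 (3R,4S)-3-(benzyloxy)-8-hydroxy-3-(hydroxymethyl)-6-methoxy-4,5-dimethylisochroman-1-one; 21 2,2-dimethyl-6-(3-methyl-2,4-dioxopentyl)-4H-1,3-dioxin-4-one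
Product: 25 [(3R,4S)-3-(benzyloxy)-8-hydroxy-6-methoxy-4,5-dimethyl-1-oxoisochroman-3-yl]methyl 2,4-dihydroxy-5,6-dimethylbenzoate, via acylketene 22 (not isolated), via triketo ester 23 (not isolated), via aldol adduct 24 (not isolated)
Conditions: PhMe, 110 °C; then Cs2CO3, CH2Cl2/i-PrOH, rt; then AcOH
Reagents that add atoms: none
Why: Heating expels acetone from dioxinone 21 by retro-[4+2] fragmentation, and acylketene 22 is trapped by the primary hydroxyl of 18 to give triketo ester 23 (ester C–O bond). Carbonate then enolises the ester-flanked methylene, which adds to the terminal methyl ketone in a 6-(enolendo)-exo-trig aldol closure (C1'–C6' bond), and loss of water from 24 followed by enolisation gives the benzene ring with both phenols free. The closest known reaction type is the dioxinone-based acylketene capture and cycloaromatisation used for resorcylate esters, here run with a C-methylated diketo-dioxinone. No stereocentre is formed, and C3 and C4 are preserved because the benzyl lactol ether cannot open to the enolisable keto acid under heat or carbonate. The step needs O-acylation of the primary hydroxyl and not of the C8 phenol, which the hydrogen bond of that phenol to the lactone carbonyl and its lower nucleophilicity secure. It also needs the aldol mode and not Claisen closure onto the ester, which is secured because the unhindered ester-flanked methylene leads on to an aromatic ring, whereas attack by the methyl-bearing carbon would create a quaternary centre that cannot aromatise.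

Step 16
Reactants: 25 [(3R,4S)-3-(benzyloxy)-8-hydroxy-6-methoxy-4,5-dimethyl-1-oxoisochroman-3-yl]methyl 2,4-dihydroxy-5,6-dimethylbenzoate
Product: 26 [(3R,4S)-3,8-dihydroxy-6-methoxy-4,5-dimethyl-1-oxoisochroman-3-yl]methyl 2,4-dihydroxy-5,6-dimethylbenzoate
Conditions: H2 (1 atm), 10% Pd/C, EtOAc, rt
Reagents that add atoms: none
Why: Hydrogenolysis of the benzyl ketal cleaves only the O–CH2Ph bond under neutral conditions, so the hemiketal is released with retention at C3 and the esters, lactone and phenols stay intact.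

Compound list

1 | 4,5-dimethylresorcinol | Cc1cc(O)cc(O)c1C | starting material
2 | N-[(2,4-dihydroxy-5,6-dimethylphenyl)methylidene]-N-methylmethanaminium chloride | C[N+](C)=Cc1c(O)cc(O)c(C)c1C.[Cl-] | intermediate
3 | 2,4-dihydroxy-5,6-dimethylbenzaldehyde | O=Cc1c(O)cc(O)c(C)c1C | intermediate
4 | 2-hydroxy-4-methoxy-5,6-dimethylbenzaldehyde | COc1cc(O)c(C=O)c(C)c1C | intermediate
5 | 2-hydroxy-4-methoxy-5,6-dimethylbenzoic acid | COc1cc(O)c(C(=O)O)c(C)c1C | intermediate
6 | benzyl 2-(benzyloxy)-4-methoxy-5,6-dimethylbenzoate | COc1cc(OCc2ccccc2)c(C(=O)OCc2ccccc2)c(C)c1C | intermediate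
7 | 2-[3-(benzyloxy)-2-(benzyloxycarbonyl)-5-methoxy-6-methylphenyl]acetic acid | COc1cc(OCc2ccccc2)c(C(=O)OCc2ccccc2)c(CC(=O)O)c1C | intermediate
8 | (S)-4-benzyl-2-oxazolidinone | O=C1N[C@@H](Cc2ccccc2)CO1 | starting material
9 | mixed anhydride of acid 7 with pivalic acid | COc1cc(OCc2ccccc2)c(C(=O)OCc2ccccc2)c(CC(=O)OC(=O)C(C)(C)C)c1C | intermediate
10 | (S)-4-benzyl-3-{2-[3-(benzyloxy)-2-(benzyloxycarbonyl)-5-methoxy-6-methylphenyl]acetyl}oxazolidin-2-one | COc1cc(OCc2ccccc2)c(C(=O)OCc2ccccc2)c(CC(=O)N2[C@@H](Cc3ccccc3)COC2=O)c1C | intermediate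
11 | (S)-4-benzyl-3-{(2S)-2-[3-(benzyloxy)-2-(benzyloxycarbonyl)-5-methoxy-6-methylphenyl]propanoyl}oxazolidin-2-one | COc1cc(OCc2ccccc2)c(C(=O)OCc2ccccc2)c([C@H](C)C(=O)N2[C@@H](Cc3ccccc3)COC2=O)c1C | intermediate
12 | (2S)-2-[3-(benzyloxy)-2-(benzyloxycarbonyl)-5-methoxy-6-methylphenyl]propanoic acid | COc1cc(OCc2ccccc2)c(C(=O)OCc2ccccc2)c([C@H](C)C(=O)O)c1C | intermediate
13 | (2S)-2-[3-(benzyloxy)-2-(benzyloxycarbonyl)-5-methoxy-6-methylphenyl]propanoyl chloride | COc1cc(OCc2ccccc2)c(C(=O)OCc2ccccc2)c([C@H](C)C(Cl)=O)c1C | intermediate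
14 | benzyl 2-(benzyloxy)-6-[(2S)-4-diazo-3-oxobutan-2-yl]-4-methoxy-5-methylbenzoate | COc1cc(OCc2ccccc2)c(C(=O)OCc2ccccc2)c([C@H](C)C(=O)C=[N+]=[N-])c1C | intermediate
15 | benzyl 2-(benzyloxy)-6-[(2S)-4-(benzyloxy)-3-oxobutan-2-yl]-4-methoxy-5-methylbenzoate | COc1cc(OCc2ccccc2)c(C(=O)OCc2ccccc2)c([C@H](C)C(=O)COCc2ccccc2)c1C | intermediate
16 | 2-hydroxy-6-[(2S)-4-hydroxy-3-oxobutan-2-yl]-4-methoxy-5-methylbenzoic acid | COc1cc(O)c(C(=O)O)c([C@H](C)C(=O)CO)c1C | intermediate
17 | (3R,4S)-3,8-dihydroxy-3-(hydroxymethyl)-6-methoxy-4,5-dimethylisochroman-1-one | COc1cc(O)c2c(c1C)[C@H](C)[C@](O)(CO)OC2=O | intermediate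
18 | (3R,4S)-3-(benzyloxy)-8-hydroxy-3-(hydroxymethyl)-6-methoxy-4,5-dimethylisochroman-1-one | COc1cc(O)c2c(c1C)[C@H](C)[C@](OCc3ccccc3)(CO)OC2=O | intermediate
19 | 2,2,6-trimethyl-4H-1,3-dioxin-4-one | CC1=CC(=O)OC(C)(C)O1 | starting material
20 | 2,2-dimethyl-6-(2-oxobutyl)-4H-1,3-dioxin-4-one | CCC(=O)CC1=CC(=O)OC(C)(C)O1 | intermediate
21 | 2,2-dimethyl-6-(3-methyl-2,4-dioxopentyl)-4H-1,3-dioxin-4-one | CC(=O)C(C)C(=O)CC1=CC(=O)OC(C)(C)O1 | intermediate
22 | 6-methyloct-1-ene-1,3,5,7-tetrone (acylketene) | CC(=O)C(C)C(=O)CC(=O)C=C=O | intermediate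
23 | [(3R,4S)-3-(benzyloxy)-8-hydroxy-6-methoxy-4,5-dimethyl-1-oxoisochroman-3-yl]methyl 6-methyl-3,5,7-trioxooctanoate | COc1cc(O)c2c(c1C)[C@H](C)[C@](OCc3ccccc3)(COC(=O)CC(=O)CC(=O)C(C)C(C)=O)OC2=O | intermediate
24 | [(3R,4S)-3-(benzyloxy)-8-hydroxy-6-methoxy-4,5-dimethyl-1-oxoisochroman-3-yl]methyl 6-hydroxy-5,6-dimethyl-2,4-dioxocyclohexane-1-carboxylate (mixture of stereoisomers in the new ring) | COc1cc(O)c2c(c1C)[C@H](C)[C@](OCc3ccccc3)(COC(=O)C1C(=O)CC(=O)C(C)C1(C)O)OC2=O | intermediate
25 | [(3R,4S)-3-(benzyloxy)-8-hydroxy-6-methoxy-4,5-dimethyl-1-oxoisochroman-3-yl]methyl 2,4-dihydroxy-5,6-dimethylbenzoate | COc1cc(O)c2c(c1C)[C@H](C)[C@](OCc3ccccc3)(COC(=O)c1c(O)cc(O)c(C)c1C)OC2=O | intermediate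
26 | [(3R,4S)-3,8-dihydroxy-6-methoxy-4,5-dimethyl-1-oxoisochroman-3-yl]methyl 2,4-dihydroxy-5,6-dimethylbenzoate | COc1cc(O)c2c(c1C)[C@H](C)[C@](O)(COC(=O)c1c(O)cc(O)c(C)c1C)OC2=O | target

Total steps: 16. Longest linear sequence: 14 steps (steps 1–12, then 15 and 16).

Steps most likely to fail

Step 15. The acylketene may be consumed by intramolecular O-acylation through its own diketone enol (pyranone formation) before the hindered primary hydroxyl captures it, or the carbonate stage may close the triketo ester in a non-aromatising mode. The fallback makes the ester bond at the diazoketone stage and sets out from diazoketone 14 and aldehyde 3. Aldehyde 3 is dibenzylated (BnBr, K2CO3, DMF) to 2,4-bis(benzyloxy)-5,6-dimethylbenzaldehyde F1 and oxidised (NaClO2, NaH2PO4, 2-methyl-2-butene) to 2,4-bis(benzyloxy)-5,6-dimethylbenzoic acid F2. Acid F2 then undergoes O–H insertion with 14 (Rh2(OAc)4 cat., CH2Cl2, rt) to give benzyl 2-(benzyloxy)-6-[(2S)-4-{[2,4-bis(benzyloxy)-5,6-dimethylbenzoyl]oxy}-3-oxobutan-2-yl]-4-methoxy-5-methylbenzoate F3. Hydrogenolysis (H2, Pd(OH)2/C, EtOAc) removes the four benzyl groups, and 2-hydroxy-6-[(2S)-4-[(2,4-dihydroxy-5,6-dimethylbenzoyl)oxy]-3-oxobutan-2-yl]-4-methoxy-5-methylbenzoic acid F4 closes to the lactol, so the route is rejoined at target 26.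

Step 12. The acid may promote loss of the C3 oxygen substituent together with the C4 hydrogen (isocoumarin formation, which erases C4), or the free primary hydroxyl may take part through acyl shift or self-ketalisation. The fallback keeps that hydroxyl acylated during the exchange and sets out from diazoketone 14. O–H insertion into acetic acid (AcOH, Rh2(OAc)4 cat., CH2Cl2) gives benzyl 6-[(2S)-4-(acetyloxy)-3-oxobutan-2-yl]-2-(benzyloxy)-4-methoxy-5-methylbenzoate F5. Hydrogenolysis (H2, Pd/C, EtOAc) gives 6-[(2S)-4-(acetyloxy)-3-oxobutan-2-yl]-2-hydroxy-4-methoxy-5-methylbenzoic acid F6, which closes to [(3R,4S)-3,8-dihydroxy-6-methoxy-4,5-dimethyl-1-oxoisochroman-3-yl]methyl acetate F7. Ketal exchange (BnOH, PPTS, 4 Å MS) gives [(3R,4S)-3-(benzyloxy)-8-hydroxy-6-methoxy-4,5-dimethyl-1-oxoisochroman-3-yl]methyl acetate F8, and lipase-mediated deacetylation at neutral pH (Candida antarctica lipase B, pH 7 buffer/MTBE) returns to the route at 18.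

Step 9. Configuration at the α-aryl centre may be lost through a ketene, or the acid chloride may cyclise onto the neighbouring benzyl ester with loss of benzyl chloride (cyclic anhydride formation). The fallback avoids the acid chloride and the diazoketone and sets out from acid 12. Amide coupling (MeNHOMe·HCl, EDC·HCl, HOBt, i-Pr2NEt, CH2Cl2) gives benzyl 2-(benzyloxy)-4-methoxy-6-[(2S)-1-[methoxy(methyl)amino]-1-oxopropan-2-yl]-5-methylbenzoate F9. Addition of (benzyloxymethyl)lithium (from BnOCH2SnBu3 and n-BuLi, THF, −78 °C) to this Weinreb amide returns to the route at benzyloxymethyl ketone 15.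

Further compounds

F1 | step 15 | 2,4-bis(benzyloxy)-5,6-dimethylbenzaldehyde | O=Cc1c(OCc2ccccc2)cc(OCc2ccccc2)c(C)c1C
F2 | step 15 | 2,4-bis(benzyloxy)-5,6-dimethylbenzoic acid | OC(=O)c1c(OCc2ccccc2)cc(OCc2ccccc2)c(C)c1C
F3 | step 15 | benzyl 2-(benzyloxy)-6-[(2S)-4-{[2,4-bis(benzyloxy)-5,6-dimethylbenzoyl]oxy}-3-oxobutan-2-yl]-4-methoxy-5-methylbenzoate | COc1cc(OCc2ccccc2)c(C(=O)OCc2ccccc2)c([C@H](C)C(=O)COC(=O)c2c(OCc3ccccc3)cc(OCc3ccccc3)c(C)c2C)c1C
F4 | step 15 | 2-hydroxy-6-[(2S)-4-[(2,4-dihydroxy-5,6-dimethylbenzoyl)oxy]-3-oxobutan-2-yl]-4-methoxy-5-methylbenzoic acid | COc1cc(O)c(C(=O)O)c([C@H](C)C(=O)COC(=O)c2c(O)cc(O)c(C)c2C)c1C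
F5 | step 12 | benzyl 6-[(2S)-4-(acetyloxy)-3-oxobutan-2-yl]-2-(benzyloxy)-4-methoxy-5-methylbenzoate | COc1cc(OCc2ccccc2)c(C(=O)OCc2ccccc2)c([C@H](C)C(=O)COC(C)=O)c1C
F6 | step 12 | 6-[(2S)-4-(acetyloxy)-3-oxobutan-2-yl]-2-hydroxy-4-methoxy-5-methylbenzoic acid | COc1cc(O)c(C(=O)O)c([C@H](C)C(=O)COC(C)=O)c1C
F7 | step 12 | [(3R,4S)-3,8-dihydroxy-6-methoxy-4,5-dimethyl-1-oxoisochroman-3-yl]methyl acetate | COc1cc(O)c2c(c1C)[C@H](C)[C@](O)(COC(C)=O)OC2=O
F8 | step 12 | [(3R,4S)-3-(benzyloxy)-8-hydroxy-6-methoxy-4,5-dimethyl-1-oxoisochroman-3-yl]methyl acetate | COc1cc(O)c2c(c1C)[C@H](C)[C@](OCc3ccccc3)(COC(C)=O)OC2=O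
F9 | step 9 | benzyl 2-(benzyloxy)-4-methoxy-6-[(2S)-1-[methoxy(methyl)amino]-1-oxopropan-2-yl]-5-methylbenzoate | COc1cc(OCc2ccccc2)c(C(=O)OCc2ccccc2)c([C@H](C)C(=O)N(C)OC)c1C
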